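**Plan**
Retrosynthesis: the C8–C(=O) bond is cut first (aryl ketone to aryllithium plus Weinreb amide). Then C4–C4a and O1–C8a of the pyran ring are cut together, leaving a symmetric aryl iodide and a chiral oxetane that already holds C2, C3 and C4.
Enabling feature (chroman numbering): the pyran ring places carbon C4 on C4a and oxygen O1 on the adjacent C8a. This is the ortho-carbon/ipso-heteroatom pattern that a palladium/norbornene relay installs from an aryl iodide with iodine at C8a, and the C5–O, C6–Me, C7–O pattern makes both ortho positions of that iodide identical.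
Forward: the iodide (3 steps from 2-methylresorcinol) and the oxetane (5 steps from a glycerate acetonide) are made separately. Their annulation closes the only new ring, the pyran; C8 is then lithiated and acylated, and the three MOM groups are removed.
Stereochemistry: the single stereocentre, C3 (S), comes from the chiral pool (methyl (S)-glycerate acetonide); no bond to it is made or broken in the route.

Key step: step 9

Assumption: the carbinol carbon C3 of the target reads as (S) from its SMILES. The (S)-glycerate ester is the correct source because the CIP order at this carbon (O, then the carbon that becomes C2, then the CH2 that becomes C4) is the same in every intermediate.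

**Route**

Step 1
Reactants: 1 2-methylresorcinol (2-methylbenzene-1,3-diol)
Product: 2 1,3-bis(methoxymethoxy)-2-methylbenzene
Conditions: NaH (2.4 equiv), DMF, 0 °C; MOMCl (2.4 equiv), 0 °C to rt
Reagents that add atoms: chloromethyl methyl ether, COCCl
Why: Williamson-type O-alkylation of the bis-phenoxide with the α-chloro ether should give the bis-MOM ether cleanly.

Step 2
Reactants: 2 1,3-bis(methoxymethoxy)-2-methylbenzene
Product: 3 2-[3,5-bis(methoxymethoxy)-4-methylphenyl]-4,4,5,5-tetramethyl-1,3,2-dioxaborolane
Conditions: [Ir(OMe)(cod)]2 (1.5 mol%), 4,4'-di-tert-butyl-2,2'-bipyridine (3 mol%), B2pin2 (1.0 equiv), THF, 80 °C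
Reagents that add atoms: bis(pinacolato)diboron, CC1(C)OB(OC1(C)C)B1OC(C)(C)C(C)(C)O1
Why: Iridium-catalysed C–H borylation (Hartwig–Miyaura type) is sterically controlled and should take the only C–H without an ortho substituent, the one para to the methyl group.

Step 3
Reactants: 3 2-[3,5-bis(methoxymethoxy)-4-methylphenyl]-4,4,5,5-tetramethyl-1,3,2-dioxaborolane
Product: 4 5-iodo-1,3-bis(methoxymethoxy)-2-methylbenzene
Conditions: CuI (10 mol%), 1,10-phenanthroline (20 mol%), KI (1.5 equiv), MeOH/H2O, air, 80 °C
Reagents that add atoms: potassium iodide, [K+].[I-]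
Why: Copper-catalysed aerobic iododeboronation (Chan–Lam-type halogenation) replaces boron at the ipso carbon without electrophilic iodine, so the activated ring positions and the MOM acetals should stay untouched.

Step 4
Reactants: 5 methyl (4S)-2,2-dimethyl-1,3-dioxolane-4-carboxylate
Product: 7 2-[(4S)-2,2-dimethyl-1,3-dioxolan-4-yl]propan-2-ol, via methyl ketone 6 (not isolated)
Conditions: MeMgBr (3 equiv), THF, 0 °C to rt
Reagents that add atoms: methylmagnesium bromide, C[Mg]Br
Why: Twofold Grignard addition to the ester through ketone 6 gives the tertiary carbinol; addition to the α-alkoxy carbonyl is much faster than enolisation, so the (S) centre should be carried over unchanged.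

Step 5
Reactants: 7 2-[(4S)-2,2-dimethyl-1,3-dioxolan-4-yl]propan-2-ol
Product: 8 (2S)-3-methylbutane-1,2,3-triol
Conditions: Dowex 50W (H+ form), MeOH/H2O, rt
Reagents that add atoms: none
Why: Mild acid-catalysed acetal hydrolysis frees the 1,2-diol without touching the tertiary carbinol or the stereocentre, and the resin is removed by filtration from the water-soluble triol.

Step 6
Reactants: 8 (2S)-3-methylbutane-1,2,3-triol
Product: 9 (2S)-2,3-dihydroxy-3-methylbutyl 4-methylbenzenesulfonate
Conditions: TsCl (1.05 equiv), Et3N (1.2 equiv), Bu2SnO (2 mol%), CH2Cl2/THF, 0 °C to rt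
Reagents that add atoms: 4-methylbenzenesulfonyl chloride, Cc1ccc(cc1)S(=O)(=O)Cl
Why: Tin-catalysed regioselective sulfonylation through a five-membered stannylene acetal of the 1,2-diol should activate only the primary oxygen.

Step 7
Reactants: 9 (2S)-2,3-dihydroxy-3-methylbutyl 4-methylbenzenesulfonate
Product: 10 (2S)-3-hydroxy-2-(methoxymethoxy)-3-methylbutyl 4-methylbenzenesulfonate
Conditions: MOMCl (1.3 equiv), iPr2NEt (2 equiv), CH2Cl2, 0 °C
Reagents that add atoms: chloromethyl methyl ether, COCCl
Why: Alkoxymethylation with MOMCl under amine base is much faster at a secondary than at a tertiary hydroxyl, so limiting reagent at 0 °C should mask the secondary oxygen only, and the weak base should not close the hydroxy tosylate to an epoxide.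

Step 8
Reactants: 10 (2S)-3-hydroxy-2-(methoxymethoxy)-3-methylbutyl 4-methylbenzenesulfonate
Product: 11 (3S)-3-(methoxymethoxy)-2,2-dimethyloxetane
Conditions: NaH (1.2 equiv), THF, 0 °C to 40 °C
Reagents that add atoms: none
Why: Intramolecular Williamson etherification (4-exo-tet) of the tertiary alkoxide onto the primary tosylate, helped by the gem-dimethyl effect, should close the oxetane without breaking a bond to the stereocentre; with the secondary oxygen masked no epoxide can form.

Step 9
Reactants: 4 5-iodo-1,3-bis(methoxymethoxy)-2-methylbenzene, 11 (3S)-3-(methoxymethoxy)-2,2-dimethyloxetane (1.5 equiv)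
Product: 12 (3S)-3,5,7-tris(methoxymethoxy)-2,2,6-trimethyl-3,4-dihydro-2H-chromene
Conditions: Pd(OAc)2 (10 mol%), XPhos (2-dicyclohexylphosphino-2',4',6'-triisopropylbiphenyl, 20 mol%), 1-methylbicyclo[2.2.1]hept-2-ene (1 equiv), LiI (20 mol%), Cs2CO3 (2 equiv), 1,4-dioxane, 100 °C
Reagents that add atoms: none
Why: Proposed new method: a Catellani-type relay in which zerovalent palladium inserts into the C–I bond of 4, the norbornene inserts and carbonate-assisted ortho C–H palladation gives the aryl–norbornyl palladacycle of divalent palladium, which should open the Li+-activated oxetane 11 at its CH2 group by SN2-type oxidative addition to tetravalent palladium (or intercept the γ-iodo alkoxide that iodide may form reversibly from 11, an ordinary primary alkyl iodide for this relay); aryl–alkyl reductive elimination then makes C4–C4a and β-carbon elimination releases the norbornene. The closest known reaction types are the palladium/norbornene annulations of aryl iodides with epoxides to 2,3-dihydrobenzofurans and with aziridines to indolines, and the classical ortho alkylation with primary alkyl iodides, so the untested element is the oxetane as the strained electrophile. The pyran ring closes by ipso C–O reductive elimination from the aryl alkoxide complex of divalent palladium, an intramolecular Buchwald–Hartwig-type etherification through a seven-membered palladacycle that the bulky biarylphosphine should favour and that β-hydride elimination cannot divert, because the alkoxide carbon C2 is quaternary. No stereocentre is formed; C3 is carried over from 11 unchanged because none of its bonds is broken. The step needs attack at the CH2 group and not at the quaternary carbon of 11, which the SN2 character secures, and a single ortho alkylation of the symmetric iodide, which the bridgehead methyl group (fast norbornene extrusion after one alkylation) and the fast intramolecular C–O coupling should secure; as the two ortho positions of 4 are equivalent, only one constitutional isomer can form.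

Step 10
Reactants: 13 3-phenylpropanoyl chloride
Product: 14 N-methoxy-N-methyl-3-phenylpropanamide
Conditions: MeNHOMe·HCl (1.1 equiv), Et3N (2.5 equiv), CH2Cl2, 0 °C to rt
Reagents that add atoms: N,O-dimethylhydroxylamine hydrochloride, CNOC.Cl
Why: N-Acylation of the hydroxylamine by the acid chloride (Schotten–Baumann type) gives the Weinreb amide.

Step 11
Reactants: 12 (3S)-3,5,7-tris(methoxymethoxy)-2,2,6-trimethyl-3,4-dihydro-2H-chromene, 14 N-methoxy-N-methyl-3-phenylpropanamide
Product: 16 1-[(3S)-3,5,7-tris(methoxymethoxy)-2,2,6-trimethyl-3,4-dihydro-2H-chromen-8-yl]-3-phenylpropan-1-one, via C8 aryllithium 15 (not isolated)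
Conditions: n-BuLi (1.3 equiv), THF, 0 °C; then 14 (1.5 equiv), −78 °C to 0 °C
Reagents that add atoms: none
Why: Directed ortho-metalation takes the only aromatic C–H, at C8 between the ring oxygen O1 and the C7 OMOM group, and the Weinreb ketone synthesis stops at the ketone because the chelated tetrahedral adduct survives until work-up.

Step 12
Reactants: 16 1-[(3S)-3,5,7-tris(methoxymethoxy)-2,2,6-trimethyl-3,4-dihydro-2H-chromen-8-yl]-3-phenylpropan-1-one
Product: 17 1-[(3S)-3,5,7-trihydroxy-2,2,6-trimethyl-3,4-dihydro-2H-chromen-8-yl]-3-phenylpropan-1-one (target)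
Conditions: 3 M HCl, MeOH, 50 °C
Reagents that add atoms: none
Why: Acid-catalysed acetal methanolysis removes the two aryl and the one alkyl MOM ether, while the aryl ketone, the chroman ether and the C3 carbinol (no bond to it broken) should be stable.

**Compound list**
1 | 2-methylresorcinol (2-methylbenzene-1,3-diol) | Cc1c(O)cccc1O | starting material
2 | 1,3-bis(methoxymethoxy)-2-methylbenzene | Cc1c(OCOC)cccc1OCOC | intermediate
3 | 2-[3,5-bis(methoxymethoxy)-4-methylphenyl]-4,4,5,5-tetramethyl-1,3,2-dioxaborolane | Cc1c(OCOC)cc(cc1OCOC)B1OC(C)(C)C(C)(C)O1 | intermediate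
4 | 5-iodo-1,3-bis(methoxymethoxy)-2-methylbenzene | Cc1c(OCOC)cc(I)cc1OCOC | intermediate
5 | methyl (4S)-2,2-dimethyl-1,3-dioxolane-4-carboxylate | COC(=O)[C@@H]1COC(C)(C)O1 | starting material
6 | 1-[(4S)-2,2-dimethyl-1,3-dioxolan-4-yl]ethan-1-one (methyl ketone) | CC(=O)[C@@H]1COC(C)(C)O1 | intermediate
7 | 2-[(4S)-2,2-dimethyl-1,3-dioxolan-4-yl]propan-2-ol | CC(C)(O)[C@@H]1COC(C)(C)O1 | intermediate
8 | (2S)-3-methylbutane-1,2,3-triol | CC(C)(O)[C@@H](O)CO | intermediate
9 | (2S)-2,3-dihydroxy-3-methylbutyl 4-methylbenzenesulfonate | CC(C)(O)[C@@H](O)COS(=O)(=O)c1ccc(C)cc1 | intermediate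
10 | (2S)-3-hydroxy-2-(methoxymethoxy)-3-methylbutyl 4-methylbenzenesulfonate | CC(C)(O)[C@@H](OCOC)COS(=O)(=O)c1ccc(C)cc1 | intermediate
11 | (3S)-3-(methoxymethoxy)-2,2-dimethyloxetane | CC1(C)OC[C@@H]1OCOC | intermediate
12 | (3S)-3,5,7-tris(methoxymethoxy)-2,2,6-trimethyl-3,4-dihydro-2H-chromene | Cc1c(OCOC)c2c(cc1OCOC)OC(C)(C)[C@@H](OCOC)C2 | intermediate
13 | 3-phenylpropanoyl chloride | O=C(Cl)CCc1ccccc1 | starting material
14 | N-methoxy-N-methyl-3-phenylpropanamide | CON(C)C(=O)CCc1ccccc1 | intermediate
15 | [(3S)-3,5,7-tris(methoxymethoxy)-2,2,6-trimethyl-3,4-dihydro-2H-chromen-8-yl]lithium (C8 aryllithium) | Cc1c(OCOC)c2c(c([Li])c1OCOC)OC(C)(C)[C@@H](OCOC)C2 | intermediate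
16 | 1-[(3S)-3,5,7-tris(methoxymethoxy)-2,2,6-trimethyl-3,4-dihydro-2H-chromen-8-yl]-3-phenylpropan-1-one | Cc1c(OCOC)c2c(c(C(=O)CCc3ccccc3)c1OCOC)OC(C)(C)[C@@H](OCOC)C2 | intermediate
17 | 1-[(3S)-3,5,7-trihydroxy-2,2,6-trimethyl-3,4-dihydro-2H-chromen-8-yl]-3-phenylpropan-1-one | Cc1c(O)c2c(c(C(=O)CCc3ccccc3)c1O)OC(C)(C)[C@@H](O)C2 | target

**Count**
Total step count: 12.
Longest linear sequence: 8 steps (steps 4, 5, 6, 7, 8, 9, 11, 12, from glycerate 5 to target 17).

**Steps most likely to fail**

Step 9. The palladacycle may open the oxetane too slowly, since oxetanes are much poorer SN2 electrophiles than epoxides. In addition, ortho C–H palladation next to an OMOM group whose CH2 is turned toward that hydrogen may be sluggish. In either case protodeiodination, direct ipso coupling or norbornene-containing by-products could take over. The fallback makes the same two bonds one after the other by known reactions and sets out from boronate 3. CuCl2 in MeOH/H2O at 80 °C (chlorodeboronation) should give 5-chloro-1,3-bis(methoxymethoxy)-2-methylbenzene F1. Treatment with s-BuLi in THF at −78 °C should deprotonate between chlorine and OMOM (directed ortho-metalation) to give [6-chloro-2,4-bis(methoxymethoxy)-3-methylphenyl]lithium F2. Adding oxetane 11 and BF3·OEt2 at −78 °C should open the oxetane at its CH2 group and give (3S)-4-[6-chloro-2,4-bis(methoxymethoxy)-3-methylphenyl]-3-(methoxymethoxy)-2-methylbutan-2-ol F3. Intramolecular Buchwald–Hartwig etherification of the tertiary alcohol (Pd(OAc)2, a di-tert-butylbiarylphosphine, Cs2CO3, toluene, 80–100 °C) should then close the pyran ring and return to chroman 12.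

Step 11. The hindered, di-ortho-substituted aryllithium 15 may act as a base toward the α-CH2 of amide 14 instead of adding to it, returning protonated 12. The fallback sets out from 12 through the same aryllithium 15 but changes the electrophile and the oxidation level. Addition to 3-phenylpropanal at −78 °C, which is much faster than enolisation, should give 1-[(3S)-3,5,7-tris(methoxymethoxy)-2,2,6-trimethyl-3,4-dihydro-2H-chromen-8-yl]-3-phenylpropan-1-ol F4 as a mixture of carbinol epimers. Oxidation with Dess–Martin periodinane in CH2Cl2 removes the new centre and returns to ketone 16.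

Step 7. Alkylation may spill over to the tertiary hydroxyl, or the amine base may close the hydroxy tosylate to an epoxide, eroding the supply of 10. The fallback removes the selectivity question by masking the tertiary oxygen first and sets out from alcohol 7. NaH, BnBr and Bu4NI in DMF should give (4S)-4-[2-(benzyloxy)propan-2-yl]-2,2-dimethyl-1,3-dioxolane F5. Dowex 50W (H+ form) in MeOH/H2O should give (2S)-3-(benzyloxy)-3-methylbutane-1,2-diol F6. TsCl, Et3N and catalytic Bu2SnO should give (2S)-3-(benzyloxy)-2-hydroxy-3-methylbutyl 4-methylbenzenesulfonate F7. MOMCl and iPr2NEt, now with only one free hydroxyl, should give (2S)-3-(benzyloxy)-2-(methoxymethoxy)-3-methylbutyl 4-methylbenzenesulfonate F8. Hydrogenolysis (H2, Pd/C, EtOAc) should free the tertiary alcohol and return to tosylate 10.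

**Further compounds**
F1 | step 9 | 5-chloro-1,3-bis(methoxymethoxy)-2-methylbenzene | Cc1c(OCOC)cc(Cl)cc1OCOC
F2 | step 9 | [6-chloro-2,4-bis(methoxymethoxy)-3-methylphenyl]lithium | [Li]c1c(Cl)cc(OCOC)c(C)c1OCOC
F3 | step 9 | (3S)-4-[6-chloro-2,4-bis(methoxymethoxy)-3-methylphenyl]-3-(methoxymethoxy)-2-methylbutan-2-ol | CC(C)(O)[C@@H](OCOC)Cc1c(Cl)cc(OCOC)c(C)c1OCOC
F4 | step 11 | 1-[(3S)-3,5,7-tris(methoxymethoxy)-2,2,6-trimethyl-3,4-dihydro-2H-chromen-8-yl]-3-phenylpropan-1-ol (carbinol epimers) | Cc1c(OCOC)c2c(c(C(O)CCc3ccccc3)c1OCOC)OC(C)(C)[C@@H](OCOC)C2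
F5 | step 7 | (4S)-4-[2-(benzyloxy)propan-2-yl]-2,2-dimethyl-1,3-dioxolane | CC(C)(OCc1ccccc1)[C@@H]1COC(C)(C)O1
F6 | step 7 | (2S)-3-(benzyloxy)-3-methylbutane-1,2-diol | CC(C)(OCc1ccccc1)[C@@H](O)CO
F7 | step 7 | (2S)-3-(benzyloxy)-2-hydroxy-3-methylbutyl 4-methylbenzenesulfonate | CC(C)(OCc1ccccc1)[C@@H](O)COS(=O)(=O)c1ccc(C)cc1
F8 | step 7 | (2S)-3-(benzyloxy)-2-(methoxymethoxy)-3-methylbutyl 4-methylbenzenesulfonate | CC(C)(OCc1ccccc1)[C@@H](OCOC)COS(=O)(=O)c1ccc(C)cc1
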